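**Retrosynthetic overview**

1. Target 18 is a 2,3-dihydrobenzofuran (ring A = benzene, ring B = dihydrofuran). The enal is taken back to an isopropenyl group (allylic oxidation last) and the two esters to the free hydroxyls, which leads to the cis-(2R,3R)-2-isopropenyl-3-ol 11.
2. The strategy rests on the C2–C3 bond of ring B. It joins the benzylic carbinol carbon C3 to C2, which carries O1 and a CH2=C(CH3) group; this homoallylic alcohol array is what a [2,3]-Wittig shift of a benzyl 2-methylallyl ether delivers.
3. Because O1 sits on ring A ortho to the benzylic carbon, that ether has to be cyclic: the eight-membered 3-methyl-4H,6H-1,5-benzodioxocine 9, whose enol ether carbon becomes C2.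
4. 9 comes from its exocyclic alkene isomer 8, and 8 from the salicyl alcohol 5 and dichloride 6 by two Williamson etherifications; 5 comes from methyl 5-acetylsalicylate 1, whose ketone reduction sets the side-chain centre.
5. Ring order: ring A is bought, the eight-membered dioxocine ring is closed in step 5, and it is contracted to ring B in step 7.

Key step: step 7

Remark 1: the sense of induction of the bis(oxazoline)–lithium complex on this ring system cannot be derived from acyclic cases; the enantiomer of the ligand that leads to the (2R,3R) rather than the (2S,3S) series is used. Since the side-chain centre is already (R), the two outcomes are diastereomers, and the minor one should be removable at 11 or 12.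
Remark 2: ring B compounds carry benzofuran numbering (O1, C2, C3, C3a, C7a); compounds 8–10 carry 1,5-benzodioxocine numbering (O1, C2, C3, C4, O5, C6, C6a, C10a).

**Route**

Step 1
Reactants: 1 methyl 5-acetyl-2-hydroxybenzoate
Product: 2 methyl 2-hydroxy-5-[(1R)-1-hydroxyethyl]benzoate
Conditions: RuCl[(R,R)-TsDPEN](p-cymene) (1 mol%), HCO2H–Et3N (5:2), DMF, 40 °C
Reagents that add atoms: none
Why: Noyori–Ikariya asymmetric transfer hydrogenation of an aryl methyl ketone, in which the (R,R)-TsDPEN–ruthenium hydride is expected to give the (R)-1-arylethanol while the acidic medium leaves the phenol and the ester alone, so this step sets the (R) side-chain centre.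

Step 2
Reactants: 2 methyl 2-hydroxy-5-[(1R)-1-hydroxyethyl]benzoate
Product: 4 methyl 5-[(1R)-1-(tert-butyldimethylsilyloxy)ethyl]-2-hydroxybenzoate, via bis-silyl ether 3 (not isolated)
Conditions: TBSCl (2.5 equiv), imidazole, DMF, rt; extractive work-up; then K2CO3 (0.3 equiv), MeOH, 0 °C
Reagents that add atoms: tert-butyldimethylsilyl chloride, CC(C)(C)[Si](C)(C)Cl
Why: Exhaustive silylation followed by base-catalysed methanolysis differentiates the two silyl ethers, because the aryl silyl ether next to the ester leaves as a phenoxide far faster than the secondary alkyl TBS ether is cleaved (protecting-group chemistry, no stereocentre touched).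

Step 3
Reactants: 4 methyl 5-[(1R)-1-(tert-butyldimethylsilyloxy)ethyl]-2-hydroxybenzoate
Product: 5 4-[(1R)-1-(tert-butyldimethylsilyloxy)ethyl]-2-(hydroxymethyl)phenol
Conditions: LiAlH4, THF, 0 °C to rt; aq. potassium sodium tartrate work-up
Reagents that add atoms: none
Why: Hydride reduction of the methyl ester to the benzylic alcohol with LiAlH4, the phenol being carried as its aluminate and the silyl ether and carbinol centre being inert.

Step 4
Reactants: 5 4-[(1R)-1-(tert-butyldimethylsilyloxy)ethyl]-2-(hydroxymethyl)phenol; 6 3-chloro-2-(chloromethyl)prop-1-ene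
Product: 7 {5-[(1R)-1-(tert-butyldimethylsilyloxy)ethyl]-2-{[2-(chloromethyl)prop-2-en-1-yl]oxy}phenyl}methanol
Conditions: 6 (3 equiv), K2CO3, acetone, reflux
Reagents that add atoms: none
Why: Williamson etherification selective for the phenol, the only hydroxyl that K2CO3 deprotonates, with the excess of the allylic dichloride suppressing attachment of a second phenol.

Step 5
Reactants: 7 {5-[(1R)-1-(tert-butyldimethylsilyloxy)ethyl]-2-{[2-(chloromethyl)prop-2-en-1-yl]oxy}phenyl}methanol
Product: 8 8-[(1R)-1-(tert-butyldimethylsilyloxy)ethyl]-3-methylidene-3,4-dihydro-2H,6H-1,5-benzodioxocine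
Conditions: NaH (1.5 equiv), NaI (cat.), THF–DMF, 0.005 M, 0 to 40 °C
Reagents that add atoms: none
Why: Intramolecular Williamson etherification (8-exo-tet) of the benzylic alkoxide on the allylic chloride, helped by the reactive allylic electrophile, by the arene and the sp2 carbon in the chain and by high dilution; direct and allylic (SN2') displacement give the same product by symmetry.

Step 6
Reactants: 8 8-[(1R)-1-(tert-butyldimethylsilyloxy)ethyl]-3-methylidene-3,4-dihydro-2H,6H-1,5-benzodioxocine
Product: 9 8-[(1R)-1-(tert-butyldimethylsilyloxy)ethyl]-3-methyl-4H,6H-1,5-benzodioxocine (ring Z enol ether)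
Conditions: t-BuOK (0.5 equiv), DMSO, rt
Reagents that add atoms: none
Why: Base-mediated prototropic allyl-to-propenyl ether isomerisation through the oxyallyl anion, expected to start at the allylic CH2 next to the aryloxy oxygen (the more acidic of the two allylic positions) and to give the ring-enforced Z enol ether; no stereocentre is involved.

Step 7
Reactants: 9 8-[(1R)-1-(tert-butyldimethylsilyloxy)ethyl]-3-methyl-4H,6H-1,5-benzodioxocine
Product: 11 (2R,3R)-5-[(1R)-1-(tert-butyldimethylsilyloxy)ethyl]-2-(prop-1-en-2-yl)-2,3-dihydro-1-benzofuran-3-ol, via lithiated ether 10 (not isolated)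
Conditions: t-BuLi (1.5 equiv), C2-symmetric 2,2'-(pentane-3,3-diyl)bis(4-isopropyl-4,5-dihydrooxazole) (1.5 equiv, whichever enantiomer gives the drawn configuration), hexane, −78 °C; then aq. NH4Cl
Reagents that add atoms: tert-butyllithium, [Li]C(C)(C)C (lithium in intermediate 10 only)
Why: Proposed new method: the ligand-bound t-BuLi removes one benzylic hydrogen at C6 (alpha to O5 and to the arene), and the alpha-oxy benzyllithium 10 bonds through carbon to the enol ether carbon C2 while the allylic C4–O5 bond breaks and the double bond moves to C3=C4, a suprafacial five-centre, six-electron [2,3]-Wittig shift that here runs across the eight-membered ring. The closest known reactions are the [2,3]-Wittig ring contractions of larger cyclic allyl ethers and the bis(oxazoline)/t-BuLi enantioselective [2,3]-Wittig rearrangement of acyclic benzyl allyl ethers; a contraction from eight to five ring atoms onto an enol ether terminus is without precedent. Ring B (C6–C6a–C10a–O1–C2 of 9, which is C3–C3a–C7a–O1–C2 of the benzofuran) closes by transannular C–C bond formation in a 5-exo-trig sense, the attacked C2=C3 double bond lying outside the new ring. The two carbons of the new bond are held at once by the five-membered envelope of the shift and by the nascent ring B, a bicyclo[3.3.0] transition state that can only be cis-fused, so the C3 oxygen and the C2 isopropenyl group must end on the same face; the absolute (2R,3R) sense rests on the chiral ligand–lithium complex, which should select one benzylic hydrogen and hold the lithiated carbon until it shifts with inversion, the remote (R) side-chain centre giving no help. The step needs site selectivity for C6–H over the allylic C4–H, the vinylic C2–H and the side-chain benzylic C–H, which the substrate offers because C6–H is the only unhindered hydrogen flanked by both an ether oxygen and the arene, and it needs the [2,3] path to beat the [1,2] shift, which the low temperature and the fixed Z geometry of the ring alkene favour.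

Step 8
Reactants: 11 (2R,3R)-5-[(1R)-1-(tert-butyldimethylsilyloxy)ethyl]-2-(prop-1-en-2-yl)-2,3-dihydro-1-benzofuran-3-ol
Product: 12 (2R,3R)-5-[(1R)-1-(tert-butyldimethylsilyloxy)ethyl]-2-(prop-1-en-2-yl)-2,3-dihydro-1-benzofuran-3-yl acetate
Conditions: Ac2O, pyridine, DMAP (cat.), CH2Cl2, 0 °C to rt
Reagents that add atoms: acetic anhydride, CC(=O)OC(C)=O
Why: DMAP-catalysed O-acetylation of the secondary benzylic alcohol, which takes place at oxygen and so retains the (3R) configuration.

Step 9
Reactants: 12 (2R,3R)-5-[(1R)-1-(tert-butyldimethylsilyloxy)ethyl]-2-(prop-1-en-2-yl)-2,3-dihydro-1-benzofuran-3-yl acetate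
Product: 13 (2R,3R)-5-[(1R)-1-hydroxyethyl]-2-(prop-1-en-2-yl)-2,3-dihydro-1-benzofuran-3-yl acetate
Conditions: TBAF, AcOH (1:1), THF, rt
Reagents that add atoms: none
Why: Fluoride-mediated cleavage of the secondary TBS ether, buffered with acetic acid so that the C3 acetate is neither cleaved nor eliminated toward the benzofuran and the benzylic carbinol is not ionised.

Step 10
Reactants: 13 (2R,3R)-5-[(1R)-1-hydroxyethyl]-2-(prop-1-en-2-yl)-2,3-dihydro-1-benzofuran-3-yl acetate; 14 angelic acid, (2Z)-2-methylbut-2-enoic acid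
Product: 16 (1R)-1-[(2R,3R)-3-acetoxy-2-(prop-1-en-2-yl)-2,3-dihydro-1-benzofuran-5-yl]ethyl (2Z)-2-methylbut-2-enoate, via mixed anhydride 15 (not isolated)
Conditions: 14, 2,4,6-trichlorobenzoyl chloride, Et3N, toluene, rt; then 13, 70 °C
Reagents that add atoms: 2,4,6-trichlorobenzoyl chloride, O=C(Cl)c1c(Cl)cc(Cl)cc1Cl (acyl group in intermediate 15 only)
Why: Yamaguchi-type esterification through the mixed anhydride, whose hindered trichlorobenzoyl carbonyl directs the alcohol to the angeloyl carbonyl; leaving out a nucleophilic catalyst is meant to keep the Z alkene from isomerising to the tiglate, and acylation at oxygen retains the (R) centre.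

Step 11
Reactants: 16 (1R)-1-[(2R,3R)-3-acetoxy-2-(prop-1-en-2-yl)-2,3-dihydro-1-benzofuran-5-yl]ethyl (2Z)-2-methylbut-2-enoate
Product: 17 (1R)-1-[(2R,3R)-3-acetoxy-2-(3-hydroxyprop-1-en-2-yl)-2,3-dihydro-1-benzofuran-5-yl]ethyl (2Z)-2-methylbut-2-enoate
Conditions: SeO2 (0.3 equiv), t-BuOOH (3 equiv), CH2Cl2, rt
Reagents that add atoms: tert-butyl hydroperoxide, CC(C)(C)OO (oxygen atom, passed on through SeO2, O=[Se]=O)
Why: Selenium dioxide allylic oxidation (ene reaction followed by [2,3]-sigmatropic shift, run catalytically with t-BuOOH) at the methyl group of the 1,1-disubstituted alkene, preferred over the hindered, oxygen-deactivated C2 methine and over the electron-poor angelate alkene; any enal formed alongside converges in step 12.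

Step 12
Reactants: 17 (1R)-1-[(2R,3R)-3-acetoxy-2-(3-hydroxyprop-1-en-2-yl)-2,3-dihydro-1-benzofuran-5-yl]ethyl (2Z)-2-methylbut-2-enoate
Product: 18 (1R)-1-[(2R,3R)-3-acetoxy-2-(3-oxoprop-1-en-2-yl)-2,3-dihydro-1-benzofuran-5-yl]ethyl (2Z)-2-methylbut-2-enoate (CNP0294391.3)
Conditions: MnO2 (activated, excess), CH2Cl2, rt
Reagents that add atoms: none
Why: Chemoselective oxidation of the primary allylic alcohol to the enal with MnO2 under neutral conditions, which avoid base-induced opening of ring B through loss of the aryloxide beta to the new enal and leave all three stereocentres untouched.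

**Compound list**

1 | methyl 5-acetyl-2-hydroxybenzoate (methyl 5-acetylsalicylate) | COC(=O)c1cc(C(C)=O)ccc1O | starting material
2 | methyl 2-hydroxy-5-[(1R)-1-hydroxyethyl]benzoate | COC(=O)c1cc([C@@H](C)O)ccc1O | intermediate
3 | methyl 2-(tert-butyldimethylsilyloxy)-5-[(1R)-1-(tert-butyldimethylsilyloxy)ethyl]benzoate (not isolated) | COC(=O)c1cc([C@@H](C)O[Si](C)(C)C(C)(C)C)ccc1O[Si](C)(C)C(C)(C)C | intermediate
4 | methyl 5-[(1R)-1-(tert-butyldimethylsilyloxy)ethyl]-2-hydroxybenzoate | COC(=O)c1cc([C@@H](C)O[Si](C)(C)C(C)(C)C)ccc1O | intermediate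
5 | 4-[(1R)-1-(tert-butyldimethylsilyloxy)ethyl]-2-(hydroxymethyl)phenol | OCc1cc([C@@H](C)O[Si](C)(C)C(C)(C)C)ccc1O | intermediate
6 | 3-chloro-2-(chloromethyl)prop-1-ene | C=C(CCl)CCl | starting material
7 | {5-[(1R)-1-(tert-butyldimethylsilyloxy)ethyl]-2-{[2-(chloromethyl)prop-2-en-1-yl]oxy}phenyl}methanol | OCc1cc([C@@H](C)O[Si](C)(C)C(C)(C)C)ccc1OCC(=C)CCl | intermediate
8 | 8-[(1R)-1-(tert-butyldimethylsilyloxy)ethyl]-3-methylidene-3,4-dihydro-2H,6H-1,5-benzodioxocine | C=C1COCc2cc([C@@H](C)O[Si](C)(C)C(C)(C)C)ccc2OC1 | intermediate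
9 | 8-[(1R)-1-(tert-butyldimethylsilyloxy)ethyl]-3-methyl-4H,6H-1,5-benzodioxocine | C/C1=C/Oc2ccc([C@@H](C)O[Si](C)(C)C(C)(C)C)cc2COC1 | intermediate
10 | (6R)-8-[(1R)-1-(tert-butyldimethylsilyloxy)ethyl]-6-lithio-3-methyl-4H,6H-1,5-benzodioxocine (not isolated; drawn as the epimer that gives 3R by inversion) | C/C1=C/Oc2ccc([C@@H](C)O[Si](C)(C)C(C)(C)C)cc2[C@@H]([Li])OC1 | intermediate
11 | (2R,3R)-5-[(1R)-1-(tert-butyldimethylsilyloxy)ethyl]-2-(prop-1-en-2-yl)-2,3-dihydro-1-benzofuran-3-ol (cis) | C=C(C)[C@H]1Oc2ccc([C@@H](C)O[Si](C)(C)C(C)(C)C)cc2[C@H]1O | intermediate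
12 | (2R,3R)-5-[(1R)-1-(tert-butyldimethylsilyloxy)ethyl]-2-(prop-1-en-2-yl)-2,3-dihydro-1-benzofuran-3-yl acetate | C=C(C)[C@H]1Oc2ccc([C@@H](C)O[Si](C)(C)C(C)(C)C)cc2[C@H]1OC(C)=O | intermediate
13 | (2R,3R)-5-[(1R)-1-hydroxyethyl]-2-(prop-1-en-2-yl)-2,3-dihydro-1-benzofuran-3-yl acetate | C=C(C)[C@H]1Oc2ccc([C@@H](C)O)cc2[C@H]1OC(C)=O | intermediate
14 | angelic acid, (2Z)-2-methylbut-2-enoic acid | C/C=C(/C)C(=O)O | starting material
15 | (2Z)-2-methylbut-2-enoic 2,4,6-trichlorobenzoic anhydride (not isolated) | C/C=C(/C)C(=O)OC(=O)c1c(Cl)cc(Cl)cc1Cl | intermediate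
16 | (1R)-1-[(2R,3R)-3-acetoxy-2-(prop-1-en-2-yl)-2,3-dihydro-1-benzofuran-5-yl]ethyl (2Z)-2-methylbut-2-enoate | C=C(C)[C@H]1Oc2ccc([C@@H](C)OC(=O)/C(C)=C\C)cc2[C@H]1OC(C)=O | intermediate
17 | (1R)-1-[(2R,3R)-3-acetoxy-2-(3-hydroxyprop-1-en-2-yl)-2,3-dihydro-1-benzofuran-5-yl]ethyl (2Z)-2-methylbut-2-enoate | C=C(CO)[C@H]1Oc2ccc([C@@H](C)OC(=O)/C(C)=C\C)cc2[C@H]1OC(C)=O | intermediate
18 | (1R)-1-[(2R,3R)-3-acetoxy-2-(3-oxoprop-1-en-2-yl)-2,3-dihydro-1-benzofuran-5-yl]ethyl (2Z)-2-methylbut-2-enoate | C=C(C=O)[C@H]1Oc2ccc([C@@H](C)OC(=O)/C(C)=C\C)cc2[C@H]1OC(C)=O | target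

**Step count**

Total: 12 steps. Longest linear sequence: 12 steps (1 to 18); 6 and 14 enter as purchased reactants.

**Steps most likely to fail**

1. Step 7 (proposed new method). The base may deprotonate at another site (vinylic C2–H, allylic C4–H), the anion may take the [1,2] path, the transannular geometry may not be reached, or the ligand may give poor facial control. The fallback uses known chemistry and closes ring B through the O1–C2 bond; it sets out from 5 and returns at 11.
   - MnO2 (CH2Cl2, rt) should oxidise the benzylic alcohol of 5 to 2-hydroxy-5-[(1R)-1-(tert-butyldimethylsilyloxy)ethyl]benzaldehyde F1.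
   - TIPSCl and imidazole (DMF) would protect the phenol as 5-[(1R)-1-(tert-butyldimethylsilyloxy)ethyl]-2-(triisopropylsilyloxy)benzaldehyde F2.
   - Horner–Wadsworth–Emmons olefination with lithiated diethyl (2-methylallyl)phosphonate (n-BuLi, THF, −78 °C to rt) should give the E diene tert-butyl{(1R)-1-[3-[(1E)-3-methylbuta-1,3-dien-1-yl]-4-(triisopropylsilyloxy)phenyl]ethoxy}dimethylsilane F3.
   - Shi epoxidation (D-fructose-derived ketone, KHSO5 as the triple salt 2KHSO5·KHSO4·K2SO4, K2CO3, MeCN–dimethoxymethane–buffer, 0 °C) is expected to epoxidise the trans-disubstituted styrene double bond, not the 1,1-disubstituted one, and to give tert-butyldimethyl{(1R)-1-[3-[(2R,3R)-3-(prop-1-en-2-yl)oxiran-2-yl]-4-(triisopropylsilyloxy)phenyl]ethoxy}silane F4.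
   - TBAF (1 equiv, THF, −20 °C) should cleave only the aryl silyl ether to 4-[(1R)-1-(tert-butyldimethylsilyloxy)ethyl]-2-[(2R,3R)-3-(prop-1-en-2-yl)oxiran-2-yl]phenol F5.
   - Pd(PPh3)4 (5 mol%, THF, rt) would then cyclise F5 to 11: zerovalent palladium ionises the vinyl epoxide with inversion, and the phenol attacks the π-allyl terminus next to the carbinol (5-exo) anti to the metal. The net retention at C2 turns the trans epoxide into the cis (2R,3R) ring B.

2. Step 6. The prototropic shift may run toward the benzylic ether oxygen (poor regioselectivity) or stall. The fallback makes the ring enol ether with the alkene already in place, by closing the aryl–oxygen–vinyl bond; it sets out from 5, returns at 9 and also bypasses steps 4 and 5.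
   - Propargyl alcohol would be carbometallated (MeMgBr, CuI cat., THF) and quenched with I2 to give (2Z)-3-iodo-2-methylprop-2-en-1-ol F6.
   - CBr4 and PPh3 (CH2Cl2, 0 °C) would convert F6 into (1Z)-3-bromo-1-iodo-2-methylprop-1-ene F7.
   - The disodium salt of 5 (NaH 2.1 equiv, THF, 0 °C) should be alkylated by one equivalent of F7 at the more basic benzylic alkoxide, giving 2-({[(2Z)-3-iodo-2-methylprop-2-en-1-yl]oxy}methyl)-4-[(1R)-1-(tert-butyldimethylsilyloxy)ethyl]phenol F8.
   - Intramolecular Ullmann-type O-vinylation (CuI, N,N-dimethylglycine, Cs2CO3, dioxane, 90 °C, high dilution), which keeps the alkene geometry, should close the eight-membered ring to 9.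

3. Step 11. The selenium ene step may show poor site selectivity (attack at the C2 methine or at the angelate methyls), over-oxidise, or cause acid-induced loss of the C3 acetate with aromatisation of ring B. The fallback replaces the selenium oxidant by singlet oxygen; it sets out from 16 and returns at 17.
   - Schenck ene photooxygenation (O2, tetraphenylporphyrin cat., visible light, CH2Cl2, 0 °C) should leave the electron-poor angelate alone and give the allylic hydroperoxide (1R)-1-[(2R,3R)-3-acetoxy-2-(3-hydroperoxyprop-1-en-2-yl)-2,3-dihydro-1-benzofuran-5-yl]ethyl (2Z)-2-methylbut-2-enoate F9.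
   - PPh3 (CH2Cl2, 0 °C) would reduce F9 to 17, which enters step 12 unchanged.

**Further compounds**

F1 | step 7 | 2-hydroxy-5-[(1R)-1-(tert-butyldimethylsilyloxy)ethyl]benzaldehyde | O=Cc1cc([C@@H](C)O[Si](C)(C)C(C)(C)C)ccc1O
F2 | step 7 | 5-[(1R)-1-(tert-butyldimethylsilyloxy)ethyl]-2-(triisopropylsilyloxy)benzaldehyde | O=Cc1cc([C@@H](C)O[Si](C)(C)C(C)(C)C)ccc1O[Si](C(C)C)(C(C)C)C(C)C
F3 | step 7 | tert-butyl{(1R)-1-[3-[(1E)-3-methylbuta-1,3-dien-1-yl]-4-(triisopropylsilyloxy)phenyl]ethoxy}dimethylsilane | C=C(C)/C=C/c1cc([C@@H](C)O[Si](C)(C)C(C)(C)C)ccc1O[Si](C(C)C)(C(C)C)C(C)C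
F4 | step 7 | tert-butyldimethyl{(1R)-1-[3-[(2R,3R)-3-(prop-1-en-2-yl)oxiran-2-yl]-4-(triisopropylsilyloxy)phenyl]ethoxy}silane | C=C(C)[C@H]1O[C@@H]1c1cc([C@@H](C)O[Si](C)(C)C(C)(C)C)ccc1O[Si](C(C)C)(C(C)C)C(C)C
F5 | step 7 | 4-[(1R)-1-(tert-butyldimethylsilyloxy)ethyl]-2-[(2R,3R)-3-(prop-1-en-2-yl)oxiran-2-yl]phenol | C=C(C)[C@H]1O[C@@H]1c1cc([C@@H](C)O[Si](C)(C)C(C)(C)C)ccc1O
F6 | step 6 | (2Z)-3-iodo-2-methylprop-2-en-1-ol | OC/C(C)=C\I
F7 | step 6 | (1Z)-3-bromo-1-iodo-2-methylprop-1-ene | BrC/C(C)=C\I
F8 | step 6 | 2-({[(2Z)-3-iodo-2-methylprop-2-en-1-yl]oxy}methyl)-4-[(1R)-1-(tert-butyldimethylsilyloxy)ethyl]phenol | Oc1ccc([C@@H](C)O[Si](C)(C)C(C)(C)C)cc1COC/C(C)=C\I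
F9 | step 11 | (1R)-1-[(2R,3R)-3-acetoxy-2-(3-hydroperoxyprop-1-en-2-yl)-2,3-dihydro-1-benzofuran-5-yl]ethyl (2Z)-2-methylbut-2-enoate | C=C(COO)[C@H]1Oc2ccc([C@@H](C)OC(=O)/C(C)=C\C)cc2[C@H]1OC(C)=O
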